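**Retrosynthetic overview**

1. Abyssomicin N ⇒ (desilylation; Dieckmann closure C2–C3 of the eight-membered ring, the last ring) tricyclic lactone 22.
2. 22 ⇒ (key cascade) 8-oxabicyclo[3.2.1]octan-2-one 19: C10 shifts from C16 to the C15 carbonyl carbon, which contracts the cycloheptanone to the cyclohexane and enlarges the tetrahydrofuran O–C16–C10–C11–C12 to the tetrahydropyran O–C16–C15–C10–C11–C12; the C16 oxocarbenium ion closes onto C8 (cyclopentane) and the C15 oxygen onto C1 (butanolide).
3. Enabling feature: the vicinal pair C15 (tertiary carbon with the lactone oxygen) / C16 (carbon with the ether oxygen of the tetrahydropyran) is the retron of an α-alkoxy ketone 1,2-shift, and C8 (α to the C7 ketone) lies four atoms from C16 through C9–C10.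
4. 19 ⇒ oxidopyrylium [5+2] adduct 7 (Achmatowicz pyranone from 5-methylfurfural, plus a vinyl ether) and vinyl ketone 15 (from meso-2,4-dimethylglutaric anhydride), joined by a Mukaiyama–Michael addition; C10, C11 and C13 are set by exo-face attack on the oxygen-bridged bicycle.
5. Ring order: pyranone → oxygen-bridged cycloheptenone → (key step) cyclohexane, tetrahydropyran, cyclopentane, butanolide → eight-membered enol ring.

Key step: step 15

Remark: atoms are called C1–C16 as in the abyssomicin skeleton (C1 lactone carbonyl, C2=C3 enol, C4 and C6 methyl-bearing, C7 ketone, C8, C9, C10, C11 carbinol, C12 methyl-bearing ether carbon, C13 methyl-bearing, C14, C15 lactone-oxygen carbon, C16 ether carbon); the same labels are used for the intermediates.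
Remark: the vinyl ether is assumed to add to the oxidopyrylium with its oxygen-bearing carbon at the methyl-bearing terminus (C12), as is usual for donor alkenes; both C11 epimers of the adduct converge in step 6.
Remark: the enantiomer of each chiral catalyst (steps 4 and 8) is chosen to give the configuration written in the SMILES.

**Step 1**
Reactants: 1 5-methylfurfural; 2 methyl acetate
Product: 3 methyl 3-hydroxy-3-(5-methylfuran-2-yl)propanoate (racemic)
Conditions: LiN(i-Pr)2, THF, −78 °C; then 1; aq. NH4Cl
Reagents that add atoms: none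
Why: Lithium enolate aldol addition to a non-enolisable aldehyde; the new carbinol centre needs no control because it becomes sp2 in the pyrylium of step 4.

**Step 2**
Reactants: 3
Product: 4 methyl 2-(6-hydroxy-6-methyl-3-oxo-3,6-dihydro-2H-pyran-2-yl)acetate (racemic, hemiketal epimers)
Conditions: NBS, NaHCO3, NaOAc, THF/H2O (4:1), 0 °C
Reagents that add atoms: water, O
Why: Achmatowicz rearrangement, in which oxidation of the 2-furylcarbinol gives the cis-enedione that closes to the pyranone hemiketal.

**Step 3**
Reactants: 4
Product: 5 methyl 2-{6-methyl-6-[4-(methylsulfanyl)benzoyloxy]-3-oxo-3,6-dihydro-2H-pyran-2-yl}acetate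
Conditions: 4-(methylsulfanyl)benzoyl chloride, pyridine, DMAP (cat.), CH2Cl2, 0 °C
Reagents that add atoms: 4-(methylsulfanyl)benzoyl chloride, CSc1ccc(cc1)C(Cl)=O
Why: DMAP-catalysed acylation of the hemiketal hydroxyl installs the carboxylate leaving group needed to generate the pyrylium.

**Step 4**
Reactants: 5; 6 tert-butyl vinyl ether
Product: 7 methyl 2-[(1R,5S,6S)-6-tert-butoxy-5-methyl-2-oxo-8-oxabicyclo[3.2.1]oct-3-en-1-yl]acetate (6-endo ether)
Conditions: 6 (5 equiv), chiral primary amine–thiourea catalyst of the 1-(2-aminocyclohexyl)-3-[3,5-bis(trifluoromethyl)phenyl]thiourea type (15 mol %), N,N'-bis[3,5-bis(trifluoromethyl)phenyl]thiourea (15 mol %), AcOH (15 mol %), toluene, rt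
Reagents that add atoms: none
Why: Amine-catalysed oxidopyrylium [5+2] cycloaddition, in which the primary amine condenses with the ketone, thiourea-assisted loss of the carboxylate gives an aminopyrylium ion, the donor alkene adds across C16 and C12, and the chiral catalyst shields one face and so sets both bridgeheads, while the C11 configuration (endo expected) is of no consequence.

**Step 5**
Reactants: 7
Product: 8 methyl 2-[6-endo-hydroxy-5-methyl-2-oxo-8-oxabicyclo[3.2.1]oct-3-en-1-yl]acetate
Conditions: TFA, CH2Cl2, 0 °C → rt; aq. NaHCO3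
Reagents that add atoms: none
Why: Acidolysis of the tert-butyl ether (E1 loss of isobutene) leaves the enone, the ester and the bridging ether untouched.

**Step 6**
Reactants: 8
Product: 9 methyl 2-(5-methyl-2,6-dioxo-8-oxabicyclo[3.2.1]oct-3-en-1-yl)acetate
Conditions: DMP, NaHCO3, CH2Cl2, rt
Reagents that add atoms: none
Why: Dess–Martin oxidation of the secondary alcohol, by which both C11 epimers converge on one ketone.

**Step 7**
Reactants: 9
Product: 10 methyl 2-[6-(tert-butyldimethylsilyloxy)-5-methyl-2-oxo-8-oxabicyclo[3.2.1]octa-3,6-dien-1-yl]acetate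
Conditions: TBSOTf (1.1 equiv), Et3N, CH2Cl2, −78 → 0 °C
Reagents that add atoms: tert-butyldimethylsilyl triflate, CC(C)(C)[Si](C)(C)OS(=O)(=O)C(F)(F)F
Why: Soft enolisation and silylation, which can give only one enol ether because C10 is the sole enolisable position of the two ketones (the enone has no α′ or γ hydrogen).

**Step 8**
Reactants: 11 meso-2,4-dimethylglutaric anhydride (cis-3,5-dimethyloxane-2,6-dione)
Product: 12 (2R,4S)-5-methoxy-2,4-dimethyl-5-oxopentanoic acid
Conditions: MeOH (10 equiv), (DHQD)2AQN or its pseudoenantiomer (10 mol %), Et2O, −20 °C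
Reagents that add atoms: methanol, CO
Why: Alkaloid-catalysed enantioselective methanolysis (desymmetrisation) of the meso anhydride sets C4 and C6 in one operation.

**Step 9**
Reactants: 12
Product: 14 methyl (2S,4R)-5-[methoxy(methyl)amino]-2,4-dimethyl-5-oxopentanoate, via acyl imidazolide 13 (not isolated)
Conditions: CDI, CH2Cl2, rt; then MeNH(OMe)·HCl
Reagents that add atoms: N,O-dimethylhydroxylamine hydrochloride, CNOC.Cl
Why: Amide formation through the acyl imidazolide, with no base present that is strong enough to epimerise C6.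

**Step 10**
Reactants: 14
Product: 15 methyl (2S,4R)-2,4-dimethyl-5-oxohept-6-enoate
Conditions: CH2=CHMgBr (1.2 equiv), THF, −78 → −20 °C; inverse quench into cold 1 M HCl
Reagents that add atoms: vinylmagnesium bromide, C=C[Mg]Br
Why: Acyl substitution of the N-methoxy-N-methylamide by the Grignard reagent stops at the ketone through the chelated tetrahedral intermediate and is faster than attack at the methyl ester at low temperature.

**Step 11**
Reactants: 10; 15
Product: 16 methyl 2-[7-exo-(3-(tert-butyldimethylsilyloxy)-7-methoxy-4,6-dimethyl-7-oxohept-2-en-1-yl)-5-methyl-2,6-dioxo-8-oxabicyclo[3.2.1]oct-3-en-1-yl]acetate (side-chain methyl centres as in 15; enol ether E/Z mixture)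
Conditions: 15 (1.5 equiv), HNTf2 (5 mol %), CH2Cl2, −78 °C; Et3N quench
Reagents that add atoms: none
Why: Mukaiyama–Michael addition with silyl transfer, in which the bicyclic enol ether attacks the activated vinyl ketone from the exo face (side of the oxygen bridge, setting C10) and the silyl group ends on the C7 oxygen, so that the C7 ketone emerges masked as the regiodefined C8 enol ether.

**Step 12**
Reactants: 16
Product: 17 the 6-endo-hydroxy compound (C11 carbinol) corresponding to 16
Conditions: NaBH4, MeOH/CH2Cl2 (1:1), −78 °C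
Reagents that add atoms: none
Why: Chemoselective borohydride reduction, in which the strained α-alkoxy ketone is reduced faster than the hindered conjugated enone and hydride enters from the exo face to give the endo C11 alcohol.

**Step 13**
Reactants: 17
Product: 18 the 6-endo-(tert-butyldimethylsilyloxy) enone corresponding to 17
Conditions: TBSOTf, 2,6-lutidine, CH2Cl2, −40 → 0 °C
Reagents that add atoms: tert-butyldimethylsilyl triflate, CC(C)(C)[Si](C)(C)OS(=O)(=O)C(F)(F)F
Why: Silylation of the secondary alcohol, for which the silyl triflate has no competing substrate because the enone cannot enolise.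

**Step 14**
Reactants: 18
Product: 19 methyl 2-[6-endo-(tert-butyldimethylsilyloxy)-7-exo-(3-(tert-butyldimethylsilyloxy)-7-methoxy-4,6-dimethyl-7-oxohept-2-en-1-yl)-4-exo,5-dimethyl-2-oxo-8-oxabicyclo[3.2.1]octan-1-yl]acetate
Conditions: Me2CuLi (from CuI and MeLi, 3 equiv), Et2O, −78 → −30 °C; aq. NH4Cl/NH3
Reagents that add atoms: lithium dimethylcuprate, [Li+].C[Cu-]C
Why: Cuprate conjugate addition to the enone from the face of the oxygen bridge, anti to the two-carbon bridge and its endo silyloxy group, which sets C13.

**Step 15**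
Reactants: 19
Product: 22 tricyclic lactone (2-oxabicyclo[2.2.2]octane O–C16/C12 fused to the cyclopentane C15–C16–C8–C9–C10 and to the C15–O–C1 butanolide; C11 silyl ether; C8 carries the 5-methoxy-2,4-dimethyl-5-oxopentanoyl chain), via tricyclic trimethylsilyl ether 20 (not isolated), via tertiary hydroxy ester 21 (not isolated)
Conditions: TMSOTf (1.5 equiv), CH2Cl2 (0.01 M), −78 → −20 °C; then MeOH, PPTS, rt; aq. NaHCO3
Reagents that add atoms: none
Why: Proposed new method: O-silylation of the C15 ketone gives a silyloxocarbenium ion to which the C16–C10 bond (axial on the oxanone ring, antiperiplanar to a lone pair of the bridging oxygen) migrates in a pinacol-type 1,2-shift, so that C15 is inserted into the tetrahydrofuran ring and a 2-oxabicyclo[2.2.2]octyl oxocarbenium ion centred on C16 results; the closest known reaction types are the α-ketol rearrangement and the pinacol-type rearrangement of 1-alkoxybicyclooctyl cations for the shift, and the intramolecular Mukaiyama addition of silyl enol ethers to cyclic oxocarbenium ions (C-glycoside synthesis) for the capture. The oxocarbenium ion is trapped by the tethered C8 silyl enol ether in a 5-exo-trig closure of the cyclopentane; PPTS/MeOH then cleaves the tertiary C15 trimethylsilyl ether and the alcohol closes the butanolide on the neighbouring methyl ester (5-exo-trig acyl substitution), which makes the sequence irreversible. C15 is fixed because the shift is suprafacial with retention at C10 and C15 becomes a bridgehead; C16 is fixed because the enol ether can reach only the face of the oxocarbenium ion on which its tether (exo C9 on C10) lies; C8 follows the preference of the acyl chain for the convex side of the new bicycle and can later equilibrate by enolisation. The step needs the shift to win over direct aldol addition and over other migrations: the exo chain cannot reach C15, migration of the exocyclic CH2CO2Me group would give a bridgehead oxocarbenium ion, and C11 is kept as a silyl ether and not as a ketone so that C10 stays a good migrating group.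

**Step 16**
Reactants: 22
Product: 23 11-O-(tert-butyldimethylsilyl)abyssomicin N
Conditions: LiN(SiMe3)2 (3.5 equiv), THF, −78 → −20 °C; aq. NH4Cl
Reagents that add atoms: none
Why: Dieckmann (intramolecular Claisen) condensation of the lactone enolate (C2) with the C3 methyl ester closes the eight-membered ring, driven by deprotonation of the β-keto lactone, which is obtained as the chelated enol with the ring-cis C2=C3 bond, while C8 can equilibrate to the configuration that allows closure.

**Step 17**
Reactants: 23
Product: 24 abyssomicin N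
Conditions: HF·pyridine, THF/pyridine, 0 °C → rt
Reagents that add atoms: none
Why: Fluoride-mediated cleavage of the secondary silyl ether under buffered, non-basic conditions frees the C11 hydroxyl without touching the enolised β-keto lactone.

**Compound list**

1 | 5-methylfurfural | Cc1ccc(C=O)o1 | starting material
2 | methyl acetate | COC(C)=O | starting material
3 | methyl 3-hydroxy-3-(5-methylfuran-2-yl)propanoate (racemic) | COC(=O)CC(O)c1ccc(C)o1 | intermediate
4 | methyl 2-(6-hydroxy-6-methyl-3-oxo-3,6-dihydro-2H-pyran-2-yl)acetate (racemic, epimers) | COC(=O)CC1OC(C)(O)C=CC1=O | intermediate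
5 | methyl 2-{6-methyl-6-[4-(methylsulfanyl)benzoyloxy]-3-oxo-3,6-dihydro-2H-pyran-2-yl}acetate (racemic, epimers) | COC(=O)CC1OC(C)(OC(=O)c2ccc(SC)cc2)C=CC1=O | intermediate
6 | tert-butyl vinyl ether | C=COC(C)(C)C | starting material
7 | methyl 2-[(1R,5S,6S)-6-tert-butoxy-5-methyl-2-oxo-8-oxabicyclo[3.2.1]oct-3-en-1-yl]acetate | COC(=O)C[C@]12C(=O)C=C[C@](C)(O1)[C@@H](OC(C)(C)C)C2 | intermediate
8 | methyl 2-[6-endo-hydroxy-5-methyl-2-oxo-8-oxabicyclo[3.2.1]oct-3-en-1-yl]acetate | COC(=O)C[C@]12C(=O)C=C[C@](C)(O1)[C@@H](O)C2 | intermediate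
9 | methyl 2-(5-methyl-2,6-dioxo-8-oxabicyclo[3.2.1]oct-3-en-1-yl)acetate | COC(=O)C[C@]12C(=O)C=C[C@](C)(O1)C(=O)C2 | intermediate
10 | methyl 2-[6-(tert-butyldimethylsilyloxy)-5-methyl-2-oxo-8-oxabicyclo[3.2.1]octa-3,6-dien-1-yl]acetate | COC(=O)C[C@]12C(=O)C=C[C@](C)(O1)C(O[Si](C)(C)C(C)(C)C)=C2 | intermediate
11 | meso-2,4-dimethylglutaric anhydride | C[C@@H]1C[C@H](C)C(=O)OC1=O | starting material
12 | (2R,4S)-5-methoxy-2,4-dimethyl-5-oxopentanoic acid | COC(=O)[C@@H](C)C[C@@H](C)C(O)=O | intermediate
13 | acyl imidazolide of 12 | COC(=O)[C@@H](C)C[C@@H](C)C(=O)n1ccnc1 | intermediate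
14 | methyl (2S,4R)-5-[methoxy(methyl)amino]-2,4-dimethyl-5-oxopentanoate | COC(=O)[C@@H](C)C[C@@H](C)C(=O)N(C)OC | intermediate
15 | methyl (2S,4R)-2,4-dimethyl-5-oxohept-6-enoate | COC(=O)[C@@H](C)C[C@@H](C)C(=O)C=C | intermediate
16 | Michael adduct (C11 ketone, C10 exo chain, C7 silyl enol ether) | COC(=O)C[C@]12C(=O)C=C[C@](C)(O1)C(=O)[C@@H]2CC=C(O[Si](C)(C)C(C)(C)C)[C@H](C)C[C@H](C)C(=O)OC | intermediate
17 | endo C11 alcohol of 16 | COC(=O)C[C@]12C(=O)C=C[C@](C)(O1)[C@@H](O)[C@@H]2CC=C(O[Si](C)(C)C(C)(C)C)[C@H](C)C[C@H](C)C(=O)OC | intermediate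
18 | C11 tert-butyldimethylsilyl ether of 17 | COC(=O)C[C@]12C(=O)C=C[C@](C)(O1)[C@@H](O[Si](C)(C)C(C)(C)C)[C@@H]2CC=C(O[Si](C)(C)C(C)(C)C)[C@H](C)C[C@H](C)C(=O)OC | intermediate
19 | 4-exo-methyl 8-oxabicyclo[3.2.1]octan-2-one (key-step substrate) | COC(=O)C[C@]12C(=O)C[C@H](C)[C@](C)(O1)[C@@H](O[Si](C)(C)C(C)(C)C)[C@@H]2CC=C(O[Si](C)(C)C(C)(C)C)[C@H](C)C[C@H](C)C(=O)OC | intermediate
20 | rearranged tricyclic C15 trimethylsilyl ether, diester | COC(=O)[C@@H](C)C[C@@H](C)C(=O)[C@@H]1C[C@H]2[C@H](O[Si](C)(C)C(C)(C)C)[C@@]3(C)O[C@]1(CC(=O)OC)[C@]2(O[Si](C)(C)C)C[C@@H]3C | intermediate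
21 | rearranged tricyclic C15 alcohol, diester | COC(=O)[C@@H](C)C[C@@H](C)C(=O)[C@@H]1C[C@H]2[C@H](O[Si](C)(C)C(C)(C)C)[C@@]3(C)O[C@]1(CC(=O)OC)[C@]2(O)C[C@@H]3C | intermediate
22 | tricyclic lactone | COC(=O)[C@@H](C)C[C@@H](C)C(=O)[C@@H]1C[C@H]2[C@H](O[Si](C)(C)C(C)(C)C)[C@@]3(C)O[C@@]14CC(=O)O[C@@]24C[C@@H]3C | intermediate
23 | 11-O-(tert-butyldimethylsilyl)abyssomicin N | C[C@@H]1C[C@H](C)/C(O)=C2/C(=O)O[C@]34C[C@H](C)[C@]5(C)O[C@]23[C@@H](C[C@H]4[C@@H]5O[Si](C)(C)C(C)(C)C)C1=O | intermediate
24 | abyssomicin N | C[C@@H]1C[C@H](C)/C(O)=C2/C(=O)O[C@]34C[C@H](C)[C@]5(C)O[C@]23[C@@H](C[C@H]4[C@@H]5O)C1=O | target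

**Step count and risks**

Total: 17 steps. Longest linear sequence: 14 steps (steps 1–7 and 11–17); steps 8–10 make the side chain.

Steps most likely to fail:

1. Step 15 (new method). The silylated ketone may not be electrophilic enough to induce the shift. Protodesilylation of the enol ether, or proton loss from the rearranged oxocarbenium ion to an exocyclic enol ether, could then outrun ring closure. The fallback uses only known reaction types, sets out from 19 and returns at 22; in it the ring contraction occurs in the carbocycle and the oxygen ring is re-formed from a diol. The C16–O bond α to the ketone is cleaved with SmI2 (THF, −78 °C), and the samarium enolate is hydroxylated in the same flask with 2-(phenylsulfonyl)-3-phenyloxaziridine to give the ring-opened tertiary α-ketol F1 (C16–OH and C12–OH). Al(Oi-Pr)3 in toluene at 60 °C then effects a classical α-ketol rearrangement, in which C10 moves from the carbinol carbon C16 to the C15 carbonyl (cycloheptanone to acylcyclohexanol). The new C16 ketone is captured by the C12 hydroxyl as the bridged hemiketal F2; only one C15 epimer can form this hemiketal, so it is drained from the equilibrium. TMSOTf (CH2Cl2, −78 °C) ionises the hemiketal to the same oxocarbenium ion, the silyl enol ether adds as in C-glycoside synthesis, and PPTS/MeOH closes the lactone to 22.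

2. Step 4. Enantiofacial discrimination may be poor, or the alkene may add the other way round, because both pyrylium termini are substituted; an uncatalysed background reaction of the tertiary carboxylate would also erode selectivity. The fallback sets out from 5 and 6 and returns at 8. Et3N in CH2Cl2 at rt gives the racemic cycloadduct F3, and TFA gives the racemic alcohol F4. Burkholderia cepacia lipase with vinyl acetate in MTBE then resolves F4 by acylation of one enantiomer. If the unwanted enantiomer reacts, its acetate F5 is separated and unreacted 8 continues; in the opposite case the acetate of 8 is separated and methanolysed (K2CO3, MeOH) to 8.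

3. Step 16. The lactone enolate may expel the bridging ether oxygen by β-elimination, C6 may epimerise under the excess base, and closure of the medium ring on a methyl ester may be slow. The fallback sets out from 22 and returns at 23, and replaces the equilibrium ester condensation by an irreversible C-acylation at −78 °C. Me3SnOH (1,2-dichloroethane, 70 °C) hydrolyses the methyl ester selectively to the carboxylic acid F6, CDI (THF, rt) gives the acyl imidazolide F7, and LiN(SiMe3)2 (2.2 equiv, THF, −78 °C) closes the ring to 23.

**Further compounds**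

F1 | step 15 | ring-opened tertiary α-ketol (C16–OH, C12–OH, C15 ketone; C16 configuration open) | COC(=O)CC1(O)C(=O)C[C@H](C)[C@](C)(O)[C@@H](O[Si](C)(C)C(C)(C)C)[C@@H]1CC=C(O[Si](C)(C)C(C)(C)C)[C@H](C)C[C@H](C)C(=O)OC
F2 | step 15 | bridged hemiketal (2-oxabicyclo[2.2.2]octane with C16–OH and C15–OH; anomeric configuration open) | COC(=O)CC1(O)O[C@@]2(C)[C@@H](C)C[C@]1(O)[C@@H](CC=C(O[Si](C)(C)C(C)(C)C)[C@H](C)C[C@H](C)C(=O)OC)[C@@H]2O[Si](C)(C)C(C)(C)C
F3 | step 4 | racemic cycloadduct (7 and its enantiomer) | COC(=O)C[C@]12C(=O)C=C[C@](C)(O1)[C@@H](OC(C)(C)C)C2.COC(=O)C[C@@]12C(=O)C=C[C@@](C)(O1)[C@H](OC(C)(C)C)C2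
F4 | step 4 | racemic alcohol (8 and its enantiomer) | COC(=O)C[C@]12C(=O)C=C[C@](C)(O1)[C@@H](O)C2.COC(=O)C[C@@]12C(=O)C=C[C@@](C)(O1)[C@H](O)C2
F5 | step 4 | acetate of the enantiomer of 8 | COC(=O)C[C@@]12C(=O)C=C[C@@](C)(O1)[C@H](OC(C)=O)C2
F6 | step 16 | carboxylic acid from 22 (C3 acid) | OC(=O)[C@@H](C)C[C@@H](C)C(=O)[C@@H]1C[C@H]2[C@H](O[Si](C)(C)C(C)(C)C)[C@@]3(C)O[C@@]14CC(=O)O[C@@]24C[C@@H]3C
F7 | step 16 | acyl imidazolide of F6 | O=C(n1ccnc1)[C@@H](C)C[C@@H](C)C(=O)[C@@H]1C[C@H]2[C@H](O[Si](C)(C)C(C)(C)C)[C@@]3(C)O[C@@]14CC(=O)O[C@@]24C[C@@H]3C
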